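**Retrosynthetic overview**
- Feature used: C4 of the oxolane (O1–C2(aryl)–C3(CH2OH)–C4(aroyl)–C5H2) carries two one-carbon, oxygen-bearing branches, the ring C5H2–O1 and the exocyclic carbonyl carbon. With C4 they map onto C3 and the two CH2–O arms of an oxetane.
- Endgame: the aryl–C(=O) bond comes from ArMgBr addition to the C4 aldehyde and oxidation; C4 is equilibrated α to the ketone; TIPS and two benzyl groups are then removed.
- Key disconnection: O1–C5, by acid-catalysed 5-exo-tet attack of the C2 benzylic hydroxyl on the oxetane. This closes the oxolane, the only ring built in the route (the oxetane is bought as oxetan-3-one and consumed).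
- C2–C3 and both configurations come from an Evans syn-aldol of the N-(oxetan-3-ylacetyl)oxazolidinone with 3-benzyloxy-4-methoxybenzaldehyde; LiBH4 cleavage and primary TIPS protection give the cyclisation substrate.
- The oxetan-3-ylacetyl unit comes from oxetan-3-one by Wittig olefination, hydrogenation and saponification.

Key step: step 8

Remark: the oxolane is numbered O1, C2 (aryl), C3, C4, C5 in all names; the target is (2S,3R,4S), i.e. 2,3-trans-3,4-trans. 2-(Oxetan-3-yl)acetic acid is handled only as its lithium salt, because free oxetanyl carboxylic acids tend to isomerise to lactones.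

Step 1
Reactants: 1 oxetan-3-one; 2 ethyl (triphenylphosphoranylidene)acetate
Product: 3 ethyl 2-(oxetan-3-ylidene)acetate
Conditions: CH2Cl2, 0 °C to rt
Reagents that add atoms: none
Why: Wittig olefination of a strained, highly electrophilic ketone with a stabilised ylide; the ketone is symmetrical, so no geometry or stereocentre arises.

Step 2
Reactants: 3 ethyl 2-(oxetan-3-ylidene)acetate
Product: 4 ethyl 2-(oxetan-3-yl)acetate
Conditions: H2 (1 atm), 10% Pd/C, EtOAc, rt
Reagents that add atoms: none
Why: Catalytic hydrogenation of the electron-poor exocyclic alkene; the oxetane C–O bonds are not hydrogenolysed under neutral conditions.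

Step 3
Reactants: 4 ethyl 2-(oxetan-3-yl)acetate
Product: 5 lithium 2-(oxetan-3-yl)acetate
Conditions: LiOH·H2O (1.0 equiv), THF/H2O, 0 °C to rt; evaporate, dry azeotropically with toluene
Reagents that add atoms: lithium hydroxide, [Li+].[OH-]
Why: Ester saponification; the carboxylate is never protonated, which avoids acid-promoted intramolecular opening of the oxetane to a lactone.

Step 4
Reactants: 5 lithium 2-(oxetan-3-yl)acetate; 6 (S)-4-benzyl-2-oxazolidinone
Product: 8 (4S)-4-benzyl-3-[2-(oxetan-3-yl)acetyl]-1,3-oxazolidin-2-one, via mixed pivalic anhydride 7 (not isolated)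
Conditions: PivCl (1.05 equiv), Et3N (1.5 equiv), THF, −20 to 0 °C; then 6, LiCl (0.5 equiv), rt
Reagents that add atoms: none
Why: N-acylation of the oxazolidinone through a mixed anhydride under LiCl/Et3N activation; the nucleophile attacks the less hindered acyl carbon, and no strong acid is present to open the oxetane.

Step 5
Reactants: 8 (4S)-4-benzyl-3-[2-(oxetan-3-yl)acetyl]-1,3-oxazolidin-2-one; 9 3-benzyloxy-4-methoxybenzaldehyde
Product: 11 (4S)-4-benzyl-3-[(2S,3S)-3-(3-benzyloxy-4-methoxyphenyl)-3-hydroxy-2-(oxetan-3-yl)propanoyl]-1,3-oxazolidin-2-one, via Z-dibutylboron enolate 10 (not isolated)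
Conditions: Bu2BOTf (1.1 equiv), iPr2NEt (1.3 equiv), CH2Cl2, −78 to 0 °C; then 9, −78 to 0 °C; pH 7 buffer, MeOH, 30% H2O2, 0 °C
Reagents that add atoms: none
Why: Evans syn-aldol reaction: the Z-boron enolate reacts through a chair (Zimmerman–Traxler) transition state with the auxiliary carbonyl turned away from the enolate oxygen, and the aldehyde adds to the face remote from the benzyl group, which should set both new centres as the (2S,3S) syn adduct (future C3 and C2 of the oxolane); boron is held by the imide, and the non-nucleophilic triflate and hindered amine should leave the oxetane closed at low temperature.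

Step 6
Reactants: 11 (4S)-4-benzyl-3-[(2S,3S)-3-(3-benzyloxy-4-methoxyphenyl)-3-hydroxy-2-(oxetan-3-yl)propanoyl]-1,3-oxazolidin-2-one
Product: 12 (1S,2R)-1-(3-benzyloxy-4-methoxyphenyl)-2-(oxetan-3-yl)propane-1,3-diol
Conditions: LiBH4 (2 equiv), MeOH (2 equiv), THF, 0 °C
Reagents that add atoms: none
Why: Reductive cleavage of the N-acyl oxazolidinone: hydride attacks the activated exocyclic carbonyl and releases the auxiliary and the primary alcohol; no stereocentre is touched, and oxetane and benzyl ether are inert to borohydride.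

Step 7
Reactants: 12 (1S,2R)-1-(3-benzyloxy-4-methoxyphenyl)-2-(oxetan-3-yl)propane-1,3-diol
Product: 13 (1S,2R)-1-(3-benzyloxy-4-methoxyphenyl)-2-(oxetan-3-yl)-3-(triisopropylsilyloxy)propan-1-ol
Conditions: TIPSCl (1.05 equiv), imidazole (2.5 equiv), CH2Cl2, 0 °C to rt
Reagents that add atoms: triisopropylsilyl chloride, CC(C)[Si](Cl)(C(C)C)C(C)C
Why: Silyl ether formation; the bulky silyl chloride reacts at the primary hydroxyl and leaves the hindered benzylic hydroxyl as the only free nucleophile.

Step 8
Reactants: 13 (1S,2R)-1-(3-benzyloxy-4-methoxyphenyl)-2-(oxetan-3-yl)-3-(triisopropylsilyloxy)propan-1-ol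
Product: 14 [(2S,3R,4R)-2-(3-benzyloxy-4-methoxyphenyl)-3-(triisopropylsilyloxymethyl)oxolan-4-yl]methanol
Conditions: (PhO)2P(O)OH (10 mol %), toluene (0.05 M), 0 °C to rt
Reagents that add atoms: none
Why: The phosphoric acid activates the oxetane oxygen by hydrogen bonding or protonation while the C2 benzylic hydroxyl attacks one ring CH2 from the rear in an SN2 opening driven by release of about 25 kcal/mol of ring strain, and the departing oxygen becomes the CH2OH on C4. This is the established Brønsted- or Lewis-acid-catalysed intramolecular opening of 3-substituted oxetanes by a tethered alcohol, which delivers 3-(hydroxymethyl)oxolanes. The oxolane closes in the 5-exo-tet mode with formation of the O1–C5 bond. C4 is the new stereocentre, fixed by which of the two diastereotopic CH2 groups is attacked; the C3 silyloxymethyl group is gauche to the spectator oxetane arm in the transition state leading to the 3,4-cis product and anti in the other, so the 3,4-trans product should be favoured, with C2 and C3 unchanged because no bond to them is broken. The step needs chemoselection for the benzylic oxygen, secured by the TIPS ether on the only other hydroxyl, and oxetane activation without ionisation of the p-alkoxybenzylic carbinol, secured by a weak acid in an apolar solvent at or below room temperature. Any 3,4-cis epimer is not lost, since C4 becomes enolisable after steps 9 to 11 and is equilibrated there.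

Step 9
Reactants: 14 [(2S,3R,4R)-2-(3-benzyloxy-4-methoxyphenyl)-3-(triisopropylsilyloxymethyl)oxolan-4-yl]methanol
Product: 15 (2S,3R,4S)-2-(3-benzyloxy-4-methoxyphenyl)-3-(triisopropylsilyloxymethyl)oxolane-4-carbaldehyde
Conditions: Dess–Martin periodinane (1.3 equiv), pyridine (3 equiv), CH2Cl2, 0 °C to rt; crude product used directly
Reagents that add atoms: none
Why: Dess–Martin oxidation of the primary alcohol under buffered anhydrous conditions stops at the aldehyde; silyl ether, benzyl ether and oxolane are inert, and partial epimerisation at C4 would not matter because C4 is equilibrated in step 11.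

Step 10
Reactants: 15 (2S,3R,4S)-2-(3-benzyloxy-4-methoxyphenyl)-3-(triisopropylsilyloxymethyl)oxolane-4-carbaldehyde; 16 2-benzyloxy-4-bromoanisole
Product: 18 (3-benzyloxy-4-methoxyphenyl)[(2S,3R,4S)-2-(3-benzyloxy-4-methoxyphenyl)-3-(triisopropylsilyloxymethyl)oxolan-4-yl]methanol (both carbinol epimers), via arylmagnesium bromide 17 (not isolated)
Conditions: 16, Mg turnings, I2 (cat.), THF, 45 °C; then 15, THF, −78 to −20 °C; aq. NH4Cl
Reagents that add atoms: none
Why: Grignard addition to the aldehyde at low temperature; the new carbinol centre should form as a mixture, which is irrelevant because it is oxidised in step 11.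

Step 11
Reactants: 18 (3-benzyloxy-4-methoxyphenyl)[(2S,3R,4S)-2-(3-benzyloxy-4-methoxyphenyl)-3-(triisopropylsilyloxymethyl)oxolan-4-yl]methanol
Product: 19 (3-benzyloxy-4-methoxyphenyl)[(2S,3R,4S)-2-(3-benzyloxy-4-methoxyphenyl)-3-(triisopropylsilyloxymethyl)oxolan-4-yl]methanone
Conditions: Dess–Martin periodinane (1.5 equiv), pyridine, CH2Cl2, rt; work-up; then DBU (0.3 equiv), CH2Cl2, rt
Reagents that add atoms: none
Why: Dess–Martin oxidation of the benzylic carbinol gives the aryl ketone; catalytic DBU then enolises C4 reversibly and should equilibrate it to the preferred arrangement with the aroyl group trans to the C3 substituent (all-trans ring), so any C4 epimer carried from step 8 converges here.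

Step 12
Reactants: 19 (3-benzyloxy-4-methoxyphenyl)[(2S,3R,4S)-2-(3-benzyloxy-4-methoxyphenyl)-3-(triisopropylsilyloxymethyl)oxolan-4-yl]methanone
Product: 20 (3-benzyloxy-4-methoxyphenyl)[(2S,3R,4S)-2-(3-benzyloxy-4-methoxyphenyl)-3-(hydroxymethyl)oxolan-4-yl]methanone
Conditions: HF·pyridine, pyridine, THF, 0 °C to rt
Reagents that add atoms: none
Why: Fluoride-mediated cleavage of the primary silyl ether in a pyridine-buffered medium that should neither enolise the β-alkoxy ketone nor affect the benzyl ethers.

Step 13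
Reactants: 20 (3-benzyloxy-4-methoxyphenyl)[(2S,3R,4S)-2-(3-benzyloxy-4-methoxyphenyl)-3-(hydroxymethyl)oxolan-4-yl]methanone
Product: 21 (3-hydroxy-4-methoxyphenyl)[(2S,3R,4S)-2-(3-hydroxy-4-methoxyphenyl)-3-(hydroxymethyl)oxolan-4-yl]methanone (CNP0234761.1)
Conditions: H2 (1 atm), 10% Pd/C, EtOAc, rt, stopped when 20 is consumed
Reagents that add atoms: none
Why: Catalytic hydrogenolysis of the two aryl benzyl ethers; in a neutral aprotic solvent at 1 atm the O–CH2Ph bonds should cleave much faster than the ring C2–O benzylic bond is cut or the electron-rich aryl ketone is reduced.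

**Compound list**
1 | oxetan-3-one | O=C1COC1 | starting material
2 | ethyl (triphenylphosphoranylidene)acetate | CCOC(=O)C=P(c1ccccc1)(c1ccccc1)c1ccccc1 | starting material
3 | ethyl 2-(oxetan-3-ylidene)acetate | CCOC(=O)C=C1COC1 | intermediate
4 | ethyl 2-(oxetan-3-yl)acetate | CCOC(=O)CC1COC1 | intermediate
5 | lithium 2-(oxetan-3-yl)acetate | [Li+].[O-]C(=O)CC1COC1 | intermediate
6 | (S)-4-benzyl-2-oxazolidinone | O=C1OC[C@H](Cc2ccccc2)N1 | starting material
7 | 2-(oxetan-3-yl)acetic pivalic anhydride (not isolated) | CC(C)(C)C(=O)OC(=O)CC1COC1 | intermediate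
8 | (4S)-4-benzyl-3-[2-(oxetan-3-yl)acetyl]-1,3-oxazolidin-2-one | O=C1OC[C@H](Cc2ccccc2)N1C(=O)CC1COC1 | intermediate
9 | 3-benzyloxy-4-methoxybenzaldehyde | O=Cc1ccc(OC)c(OCc2ccccc2)c1 | starting material
10 | Z-dibutylboron enolate of 8 (not isolated) | CCCCB(CCCC)O/C(=C\C1COC1)N1C(=O)OC[C@@H]1Cc1ccccc1 | intermediate
11 | (4S)-4-benzyl-3-[(2S,3S)-3-(3-benzyloxy-4-methoxyphenyl)-3-hydroxy-2-(oxetan-3-yl)propanoyl]-1,3-oxazolidin-2-one | O[C@H](c1ccc(OC)c(OCc2ccccc2)c1)[C@H](C1COC1)C(=O)N1C(=O)OC[C@@H]1Cc1ccccc1 | intermediate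
12 | (1S,2R)-1-(3-benzyloxy-4-methoxyphenyl)-2-(oxetan-3-yl)propane-1,3-diol | O[C@H](c1ccc(OC)c(OCc2ccccc2)c1)[C@H](C1COC1)CO | intermediate
13 | (1S,2R)-1-(3-benzyloxy-4-methoxyphenyl)-2-(oxetan-3-yl)-3-(triisopropylsilyloxy)propan-1-ol | O[C@H](c1ccc(OC)c(OCc2ccccc2)c1)[C@H](C1COC1)CO[Si](C(C)C)(C(C)C)C(C)C | intermediate
14 | [(2S,3R,4R)-2-(3-benzyloxy-4-methoxyphenyl)-3-(triisopropylsilyloxymethyl)oxolan-4-yl]methanol (2,3-trans-3,4-trans) | OC[C@@H]1CO[C@H](c2ccc(OC)c(OCc3ccccc3)c2)[C@H]1CO[Si](C(C)C)(C(C)C)C(C)C | intermediate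
15 | (2S,3R,4S)-2-(3-benzyloxy-4-methoxyphenyl)-3-(triisopropylsilyloxymethyl)oxolane-4-carbaldehyde | O=C[C@@H]1CO[C@H](c2ccc(OC)c(OCc3ccccc3)c2)[C@H]1CO[Si](C(C)C)(C(C)C)C(C)C | intermediate
16 | 2-benzyloxy-4-bromoanisole | COc1ccc(Br)cc1OCc1ccccc1 | starting material
17 | (3-benzyloxy-4-methoxyphenyl)magnesium bromide (not isolated) | COc1ccc([Mg]Br)cc1OCc1ccccc1 | intermediate
18 | (3-benzyloxy-4-methoxyphenyl)[(2S,3R,4S)-2-(3-benzyloxy-4-methoxyphenyl)-3-(triisopropylsilyloxymethyl)oxolan-4-yl]methanol, carbinol epimers | OC(c1ccc(OC)c(OCc2ccccc2)c1)[C@@H]1CO[C@H](c2ccc(OC)c(OCc3ccccc3)c2)[C@H]1CO[Si](C(C)C)(C(C)C)C(C)C | intermediate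
19 | (3-benzyloxy-4-methoxyphenyl)[(2S,3R,4S)-2-(3-benzyloxy-4-methoxyphenyl)-3-(triisopropylsilyloxymethyl)oxolan-4-yl]methanone | O=C(c1ccc(OC)c(OCc2ccccc2)c1)[C@@H]1CO[C@H](c2ccc(OC)c(OCc3ccccc3)c2)[C@H]1CO[Si](C(C)C)(C(C)C)C(C)C | intermediate
20 | (3-benzyloxy-4-methoxyphenyl)[(2S,3R,4S)-2-(3-benzyloxy-4-methoxyphenyl)-3-(hydroxymethyl)oxolan-4-yl]methanone | O=C(c1ccc(OC)c(OCc2ccccc2)c1)[C@@H]1CO[C@H](c2ccc(OC)c(OCc3ccccc3)c2)[C@H]1CO | intermediate
21 | (3-hydroxy-4-methoxyphenyl)[(2S,3R,4S)-2-(3-hydroxy-4-methoxyphenyl)-3-(hydroxymethyl)oxolan-4-yl]methanone | COc1ccc(C(=O)[C@@H]2CO[C@H](c3ccc(OC)c(O)c3)[C@H]2CO)cc1O | target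

**Totals**
Total step count: 13. Longest linear sequence: 13 steps (1 to 21).

**Steps most likely to fail**

Step 8. What may go wrong: acid-induced ionisation at the p-alkoxybenzylic carbinol (loss of C2 integrity, elimination) may compete with a slow oxetane opening, or discrimination between the two ring CH2 groups may be weak (the latter only costs material balance until step 11). Fallback: ring opening and ring closure are separated so that no free benzylic alcohol meets an acid. Setting out from 13, the benzylic hydroxyl is acetylated (Ac2O, pyridine, DMAP) to the benzylic acetate F1. Bromotrimethylsilane (1.05 equiv, CH2Cl2, −40 °C) then opens the oxetane by bromide attack at a ring CH2 to the primary bromide trimethylsilyl ether F2, as both epimers at the new branch carbon. K2CO3 in methanol removes the acetate and the trimethylsilyl group to the bromo diol F3, whose benzylic alkoxide displaces bromide in a 5-exo-tet Williamson closure in the same flask. The sequence comes back to the route at 14, formed together with its C4 epimer, which converges in step 11.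

Step 5. What may go wrong: the strongly Lewis-acidic boron triflate may engage the Lewis-basic oxetane (ring opening, oligomerisation, incomplete enolisation), or the adduct of the electron-rich aldehyde may revert by retro-aldol during work-up. Fallback: the same syn stereodiad is built by enolate acylation and chelation-controlled reduction in the enantiomeric auxiliary series, without a strong Lewis acid. Setting out from 5, the mixed anhydride 7 is coupled with (R)-4-benzyl-2-oxazolidinone to the (4R)-imide F4. Aldehyde 9 is oxidised (NaClO2, NaH2PO4, 2-methyl-2-butene) to 3-benzyloxy-4-methoxybenzoic acid F5 and converted with oxalyl chloride into the aroyl chloride F6. F4 is deprotonated with NaHMDS (THF, −78 °C) to the chelated sodium Z-enolate F7, which is C-acylated by F6 on the face away from the benzyl group to the β-keto imide F8; this is the face opposite to the one used in the boron aldol, hence the (R)-auxiliary. Zn(BH4)2 (CH2Cl2, −20 °C) reduces the chelated ketone anti to the α-substituent to the syn-hydroxy imide F9, and LiBH4 cleavage as in step 6 brings the sequence back to the route at 12.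

Step 10. What may go wrong: the basic Grignard reagent may deprotonate the α-branched β-alkoxy aldehyde (enolisation, β-elimination with ring opening) instead of adding to it. Fallback: the ketone is formed by acyl substitution and the aldehyde is avoided. Setting out from 14, the primary alcohol is oxidised directly (TEMPO cat., PhI(OAc)2, MeCN/H2O) to the oxolane-4-carboxylic acid F10, which is coupled with N,O-dimethylhydroxylamine hydrochloride (EDC·HCl, HOBt, iPr2NEt) to the Weinreb amide F11. Addition of arylmagnesium bromide 17 (THF, 0 °C) should stop at the chelated tetrahedral adduct and, after work-up and the DBU equilibration of step 11, comes back to the route at 19.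

**Further compounds**
F1 | step 8 | (1S,2R)-1-(3-benzyloxy-4-methoxyphenyl)-2-(oxetan-3-yl)-3-(triisopropylsilyloxy)propyl acetate | CC(=O)O[C@H](c1ccc(OC)c(OCc2ccccc2)c1)[C@H](C1COC1)CO[Si](C(C)C)(C(C)C)C(C)C
F2 | step 8 | 1-(3-benzyloxy-4-methoxyphenyl)-4-bromo-2-(triisopropylsilyloxymethyl)-3-(trimethylsilyloxymethyl)butyl acetate, C1 and C2 as in 13, C3 epimers | CC(=O)O[C@H](c1ccc(OC)c(OCc2ccccc2)c1)[C@H](C(CBr)CO[Si](C)(C)C)CO[Si](C(C)C)(C(C)C)C(C)C
F3 | step 8 | 1-(3-benzyloxy-4-methoxyphenyl)-3-(bromomethyl)-2-(triisopropylsilyloxymethyl)butane-1,4-diol, C1 and C2 as in 13, C3 epimers | O[C@H](c1ccc(OC)c(OCc2ccccc2)c1)[C@H](C(CBr)CO)CO[Si](C(C)C)(C(C)C)C(C)C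
F4 | step 5 | (4R)-4-benzyl-3-[2-(oxetan-3-yl)acetyl]-1,3-oxazolidin-2-one | O=C1OC[C@@H](Cc2ccccc2)N1C(=O)CC1COC1
F5 | step 5 | 3-benzyloxy-4-methoxybenzoic acid | OC(=O)c1ccc(OC)c(OCc2ccccc2)c1
F6 | step 5 | 3-benzyloxy-4-methoxybenzoyl chloride | ClC(=O)c1ccc(OC)c(OCc2ccccc2)c1
F7 | step 5 | sodium Z-enolate of F4 | [Na]O/C(=C\C1COC1)N1C(=O)OC[C@H]1Cc1ccccc1
F8 | step 5 | (4R)-4-benzyl-3-[(2S)-3-(3-benzyloxy-4-methoxyphenyl)-2-(oxetan-3-yl)-3-oxopropanoyl]-1,3-oxazolidin-2-one | O=C(c1ccc(OC)c(OCc2ccccc2)c1)[C@H](C1COC1)C(=O)N1C(=O)OC[C@H]1Cc1ccccc1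
F9 | step 5 | (4R)-4-benzyl-3-[(2S,3S)-3-(3-benzyloxy-4-methoxyphenyl)-3-hydroxy-2-(oxetan-3-yl)propanoyl]-1,3-oxazolidin-2-one | O[C@H](c1ccc(OC)c(OCc2ccccc2)c1)[C@H](C1COC1)C(=O)N1C(=O)OC[C@H]1Cc1ccccc1
F10 | step 10 | (2S,3R,4S)-2-(3-benzyloxy-4-methoxyphenyl)-3-(triisopropylsilyloxymethyl)oxolane-4-carboxylic acid | OC(=O)[C@@H]1CO[C@H](c2ccc(OC)c(OCc3ccccc3)c2)[C@H]1CO[Si](C(C)C)(C(C)C)C(C)C
F11 | step 10 | (2S,3R,4S)-2-(3-benzyloxy-4-methoxyphenyl)-N-methoxy-N-methyl-3-(triisopropylsilyloxymethyl)oxolane-4-carboxamide | CON(C)C(=O)[C@@H]1CO[C@H](c2ccc(OC)c(OCc3ccccc3)c2)[C@H]1CO[Si](C(C)C)(C(C)C)C(C)C
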